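**Plan**

- Cuts, latest first: the C6 ester C–O bond and the C11=C13 methylene (carried as a Me2N–CH2 Mannich handle). Then C5–C6, between the Z-alkene carbon and the carbinol carbon, as an intramolecular alkenyl iodide/aldehyde (Nozaki–Hiyama–Kishi) ring closure. Then the furanone C2–C3 and C3–O bonds (aldol, oxidation, cyclodehydration), C6–C7 and C11–C13 (cuprate/Mannich on a butenolide), C7–C8 (iodoacrylate addition to a C8 aldehyde) and C9–C10 (allylation of a lactic acid acetal).
- Forward ring order: lactone (ring B), then the 3(2H)-furanone (ring A), then the ten-membered carbocycle, closed across the furanone oxygen as a nine-membered ether ring (ring C).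
- Enabling feature: C6 is an allylic carbinol between the Z-trisubstituted C4=C5 alkene and C7 of the lactone, which is the retron of an alkenylmetal/aldehyde addition. The furanone carries C3 and C10 on either side of its ring oxygen, so it holds the alkenyl iodide and the aldehyde-bearing chain in a 1,3 relation and templates the medium-ring closure.
- Stereochemistry: C10 from (S)-lactic acid (self-regeneration of the stereocentre), C8 by ligand-controlled chromium-mediated alkenylation, C7 by anti conjugate addition, C6 in the ring closure (allylic strain plus ring constraint), the Z-alkene from anti-carbomagnesiation of propargyl alcohol, the epoxide from Sharpless epoxidation.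

Key step: step 15

Remark: carbons carry germacrane numbers. C1 is the furanone carbonyl, C2=C3 the furanone alkene (ring oxygen joins C3 and C10), C4(C15)=C5 the Z-alkene, C6 the ester carbinol, C7/C8 the lactone fusion, C9 the methylene, C10(C14) the quaternary carbon, and C11, C12, C13 the lactone alpha-carbon, carbonyl and exo-methylene.

Assumption: the oxazoline–sulfonamide ligand of step 7 is taken to control the configuration at C8; the antipode that delivers the 8S carbinol is assigned by a test reaction.

**Step 1**
Reactants: 1 (S)-lactic acid; 2 pivalaldehyde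
Product: 3 (2S,5S)-2-tert-butyl-5-methyl-1,3-dioxolan-4-one
Conditions: TsOH·H2O (cat.), H2SO4 (cat.), pentane, reflux, Dean–Stark; crystallisation at −78 °C
Reagents that add atoms: none
Why: Acid-catalysed acetalisation under thermodynamic control should favour the cis dioxolanone, whose new acetal stereocentre is set by the lactic acid centre and enriched by crystallisation.

**Step 2**
Reactants: 3 (2S,5S)-2-tert-butyl-5-methyl-1,3-dioxolan-4-one; 4 allyl bromide
Product: 6 (2S,5R)-5-allyl-2-tert-butyl-5-methyl-1,3-dioxolan-4-one, via lithium enolate 5 (not isolated)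
Conditions: LiN(iPr)2, THF, −78 °C; then 4, −78 → −30 °C
Reagents that add atoms: none
Why: Enolate alkylation with self-regeneration of the stereocentre: allyl bromide should enter anti to the tert-butyl group and so fix quaternary C10 in the R series.

**Step 3**
Reactants: 6 (2S,5R)-5-allyl-2-tert-butyl-5-methyl-1,3-dioxolan-4-one
Product: 7 (2R)-2-hydroxy-N-methoxy-N,2-dimethylpent-4-enamide
Conditions: MeNH(OMe)·HCl, iPrMgCl, THF, −20 → 0 °C
Reagents that add atoms: N,O-dimethylhydroxylamine hydrochloride, CNOC.Cl
Why: Aminolysis of the acylal-type lactone by the chloromagnesium amide (Weinreb amide formation) should open the dioxolanone with loss of pivalaldehyde and leave the quaternary centre untouched.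

**Step 4**
Reactants: 7 (2R)-2-hydroxy-N-methoxy-N,2-dimethylpent-4-enamide
Product: 8 (2R)-N-methoxy-N,2-dimethyl-2-(triethylsilyloxy)pent-4-enamide
Conditions: Et3SiOTf, 2,6-lutidine, CH2Cl2, −78 → 0 °C
Reagents that add atoms: triethylsilyl trifluoromethanesulfonate, CC[Si](CC)(CC)OS(=O)(=O)C(F)(F)F
Why: Silyl ether protection of the tertiary alcohol with the silyl triflate masks it for the organometallic and enolate steps; the acid that closes ring A removes it later.

**Step 5**
Reactants: 8 (2R)-N-methoxy-N,2-dimethyl-2-(triethylsilyloxy)pent-4-enamide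
Product: 10 (3R)-3-methyl-3-(triethylsilyloxy)hex-5-en-2-one, via bromomagnesium hemiaminal adduct 9 (not isolated)
Conditions: MeMgBr, THF, 0 °C → rt; aq. NH4Cl
Reagents that add atoms: methylmagnesium bromide, C[Mg]Br
Why: Weinreb ketone synthesis: the chelated tetrahedral adduct should resist a second addition and release the methyl ketone (C1, C2) on work-up.

**Step 6**
Reactants: 10 (3R)-3-methyl-3-(triethylsilyloxy)hex-5-en-2-one
Product: 12 (3R)-3-methyl-4-oxo-3-(triethylsilyloxy)pentanal, via ozonide 11 (not isolated)
Conditions: O3, CH2Cl2, −78 °C; PPh3, −78 °C → rt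
Reagents that add atoms: ozone, [O-][O+]=O
Why: Ozonolysis with reductive work-up should cleave the only alkene to the C8 aldehyde, the ketone and silyl ether being inert.

**Step 7**
Reactants: 12 (3R)-3-methyl-4-oxo-3-(triethylsilyloxy)pentanal; 13 methyl (Z)-3-iodoprop-2-enoate
Product: 15 (5S)-5-[(2R)-2-methyl-3-oxo-2-(triethylsilyloxy)butyl]furan-2(5H)-one, via hydroxy enoate 14 (not isolated)
Conditions: CrCl2, N-[2-(4-isopropyl-4,5-dihydro-1,3-oxazol-2-yl)-6-methylphenyl]methanesulfonamide (antipode chosen for the 8S carbinol), Et3N, NiCl2 (cat.), THF, rt; work-up, then PPTS (cat.), CH2Cl2, rt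
Reagents that add atoms: none
Why: Ligand-controlled Nozaki–Hiyama–Kishi alkenylation is aldehyde-selective in the presence of the ketone, the chiral chromium sulfonamide complex should set C8 (S), and the Z-hydroxy enoate should lactonise to the butenolide (ring B).

**Step 8**
Reactants: 15 (5S)-5-[(2R)-2-methyl-3-oxo-2-(triethylsilyloxy)butyl]furan-2(5H)-one
Product: 17 (3S,4R,5S)-3-[(dimethylamino)methyl]-4-ethenyl-5-[(2R)-2-methyl-3-oxo-2-(triethylsilyloxy)butyl]oxolan-2-one, via silyl ketene acetal 16 (not isolated)
Conditions: CH2=CHMgBr, CuBr·SMe2, Me3SiCl, THF, −78 °C; then Me2N=CH2+ I−, −78 °C → rt; aq. NH4Cl/NH3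
Reagents that add atoms: vinylmagnesium bromide, C=C[Mg]Br; dimethylmethylideneammonium iodide (Eschenmoser's salt), C[N+](C)=C.[I-]
Why: Copper-mediated conjugate addition should deliver the vinyl group (C6 plus a sacrificial carbon) to C7 anti to the C8 side chain, and Mannich aminomethylation of the silyl ketene acetal at C11, anti to the new vinyl group, installs the masked exo-methylene in the same flask without a free enolate near the ketone.

**Step 9**
Reactants: 17 (3S,4R,5S)-3-[(dimethylamino)methyl]-4-ethenyl-5-[(2R)-2-methyl-3-oxo-2-(triethylsilyloxy)butyl]oxolan-2-one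
Product: 19 (3S,4R,5S)-4-(dimethoxymethyl)-3-[(dimethylamino)methyl]-5-[(2R)-2-methyl-3-oxo-2-(triethylsilyloxy)butyl]oxolan-2-one, via aldehyde 18 (not isolated)
Conditions: OsO4 (cat.), NaIO4, 2,6-lutidine, dioxane/H2O, rt; crude aldehyde, then HC(OMe)3, CeCl3·7H2O (cat.), MeOH, rt
Reagents that add atoms: trimethyl orthoformate, COC(OC)OC; methanol, CO
Why: Lemieux–Johnson cleavage of the sole alkene should give the C6 aldehyde, which is protected at once as its dimethyl acetal (acetalisation selective for the aldehyde over the hindered ketone) so that the ketone can be enolised in step 12.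

**Step 10**
Reactants: 20 propargyl alcohol
Product: 22 (Z)-3-iodo-2-methylprop-2-en-1-ol, via alkenylmagnesium alkoxide 21 (not isolated)
Conditions: MeMgBr, CuI (cat.), THF, −10 °C → rt; then I2, −10 °C
Reagents that add atoms: methylmagnesium bromide, C[Mg]Br; iodine, II
Why: Copper-catalysed anti-carbomagnesiation of the propargylic alkoxide places magnesium cis to the CH2O group through a five-membered chelate, and iodinolysis with retention should give the Z-iodoalkene that becomes C4=C5.

**Step 11**
Reactants: 22 (Z)-3-iodo-2-methylprop-2-en-1-ol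
Product: 23 (Z)-3-iodo-2-methylprop-2-enal
Conditions: MnO2, CH2Cl2, rt, dark; used at once
Reagents that add atoms: none
Why: Allylic oxidation with MnO2 under neutral conditions should give the enal without Z to E isomerisation when it is used immediately.

**Step 12**
Reactants: 19 (3S,4R,5S)-4-(dimethoxymethyl)-3-[(dimethylamino)methyl]-5-[(2R)-2-methyl-3-oxo-2-(triethylsilyloxy)butyl]oxolan-2-one; 23 (Z)-3-iodo-2-methylprop-2-enal
Product: 25 aldol adduct (beta-hydroxy ketone; mixture of C3 epimers), via lithium enolate 24 (not isolated)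
Conditions: LiN(iPr)2, THF, −78 °C; then 23, −78 °C; AcOH quench
Reagents that add atoms: none
Why: Kinetic lithium enolate aldol addition: the methyl ketone is the most acidic and least hindered site (the lactone alpha-carbon is tertiary), so the C2–C3 bond should form, giving a C3 epimer mixture that is erased in step 13.

**Step 13**
Reactants: 25 aldol adduct
Product: 26 1,3-diketone (C1 and C3 carbonyls; largely enolised)
Conditions: Dess–Martin periodinane, NaHCO3, CH2Cl2, 0 °C → rt
Reagents that add atoms: none
Why: Dess–Martin oxidation of the beta-hydroxy ketone should give the 1,3-diketone under non-acidic conditions that spare the silyl ether, acetal and Z-iodoalkene.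

**Step 14**
Reactants: 26 1,3-diketone
Product: 28 furanone aldehyde (3S,4R,5S)-3-[(dimethylamino)methyl]-5-{[(2R)-5-[(Z)-1-iodoprop-1-en-2-yl]-2-methyl-3-oxo-2,3-dihydrofuran-2-yl]methyl}-2-oxooxolane-4-carbaldehyde, via hydroxy diketone 27 (not isolated)
Conditions: 1 M aq. HCl, THF, rt; then NaHCO3 to pH 8
Reagents that add atoms: water, O
Why: Acid-mediated desilylation, 5-exo-trig hemiketalisation of the tertiary hydroxyl onto C3 and dehydration (the classical cyclodehydration route to 3(2H)-furanones) should close ring A while the same acid hydrolyses the acetal to the C6 aldehyde; C7 carries its substituent trans to both neighbours and so is not at risk from equilibration.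

**Step 15**
Reactants: 28 furanone aldehyde
Product: 31 macrocyclic alcohol (13-dimethylamino-6-hydroxy-1-oxo-3,10-epoxy-11,13-dihydrogermacra-2,4Z-dien-12,8-olide; 6R carbinol), via alkenylchromium 29 (not isolated), via chromium alkoxide 30 (not isolated)
Conditions: CrCl2 (10 equiv), NiCl2 (0.1 equiv), degassed DMSO, rt, slow addition of 28 to 0.002 M; then H2O
Reagents that add atoms: none
Why: Zerovalent nickel, formed in situ from NiCl2 and CrCl2, should insert into the C5–I bond, transmetalation to trivalent chromium gives the Z-alkenylchromium 29, and this adds to the C6 aldehyde through a chromium-bridged transition state to give alkoxide 30 (Nozaki–Hiyama–Kishi reaction). The closest known reaction type is the intramolecular Nozaki–Hiyama–Kishi closure of medium rings, including nine-membered cyclic ethers bridged across an oxygen heterocycle. The closure is a 9-exo-trig addition across the furanone oxygen (O, C10, C9, C8, C7, C6, C5, C4, C3) and at the same time the 10-exo-trig closure of the carbocycle C1–C10, with the furanone holding C3 and C10 in a 1,3 relation across its ring oxygen. C6 is the one new stereocentre: with H6 in the plane of the C4=C5 bond on the side of C3 (allylic 1,3-strain), C8 must lie on the H6 side to bridge back to C10 and the lactone carbon C11 then sits anti to the incoming C5, an arrangement that corresponds to the 6R carbinol. The step needs chemoselectivity for the aldehyde over the furanone ketone and the lactone, which the organochromium reagent provides; retention of the Z geometry, which is expected for this trisubstituted alkenyl iodide and is the only geometry that can close the ring; and an aldehyde that does not isomerise, which the saturated Mannich base at C11 secures. High dilution is needed to suppress intermolecular coupling.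

**Step 16**
Reactants: 32 (E)-2-methylbut-2-en-1-ol
Product: 33 (2R,3R)-2,3-epoxy-2-methylbutan-1-ol
Conditions: Ti(OiPr)4 (cat.), D-(−)-diethyl tartrate (cat.), tBuOOH, 4 Å molecular sieves, CH2Cl2, −20 °C
Reagents that add atoms: tert-butyl hydroperoxide, CC(C)(C)OO
Why: Sharpless asymmetric epoxidation with the D-(−)-tartrate should deliver oxygen to the face of the E-allylic alcohol that gives the (2R,3R)-epoxy alcohol, setting both epoxide stereocentres.

**Step 17**
Reactants: 33 (2R,3R)-2,3-epoxy-2-methylbutan-1-ol
Product: 34 (2S,3R)-2,3-dimethyloxirane-2-carboxylic acid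
Conditions: TEMPO (cat.), PhI(OAc)2, MeCN/H2O, rt
Reagents that add atoms: water, O
Why: TEMPO-catalysed oxidation in aqueous acetonitrile should take the primary alcohol through the aldehyde hydrate to the acid without opening the epoxide; the C2 descriptor changes to S only through the priority change.

**Step 18**
Reactants: 31 macrocyclic alcohol; 34 (2S,3R)-2,3-dimethyloxirane-2-carboxylic acid
Product: 36 C6 epoxy ester of 31 (Mannich base still in place), via mixed anhydride 35 (not isolated)
Conditions: 34, 2,4,6-trichlorobenzoyl chloride, Et3N, toluene, rt; then 31, DMAP, toluene, rt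
Reagents that add atoms: none
Why: Yamaguchi esterification through the mixed anhydride should acylate the hindered allylic C6 hydroxyl with retention at C6 and at both epoxide centres.

**Step 19**
Reactants: 36 C6 epoxy ester
Product: 38 target CNP0258430.2, via methiodide 37 (not isolated)
Conditions: MeI, MeCN, rt; evaporate; then NaHCO3, THF/H2O, rt
Reagents that add atoms: none
Why: Exhaustive N-methylation and E1cB elimination of trimethylamine from the beta-ammonio lactone (the closing stage of an Eschenmoser methylenation) should reveal the C11=C13 exo-methylene under conditions that spare the epoxide, the ester and the furanone.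

**Compound list**

1 | (S)-lactic acid | C[C@H](O)C(=O)O | starting material
2 | pivalaldehyde | CC(C)(C)C=O | starting material
3 | (2S,5S)-2-tert-butyl-5-methyl-1,3-dioxolan-4-one | C[C@@H]1O[C@H](C(C)(C)C)OC1=O | intermediate
4 | allyl bromide | C=CCBr | starting material
5 | lithium enolate of 3 (lithium 2-tert-butyl-5-methyl-1,3-dioxol-4-olate) | CC1=C(O[Li])O[C@@H](C(C)(C)C)O1 | intermediate
6 | (2S,5R)-5-allyl-2-tert-butyl-5-methyl-1,3-dioxolan-4-one | C[C@]1(CC=C)O[C@H](C(C)(C)C)OC1=O | intermediate
7 | (2R)-2-hydroxy-N-methoxy-N,2-dimethylpent-4-enamide | C=CC[C@@](C)(O)C(=O)N(C)OC | intermediate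
8 | (2R)-N-methoxy-N,2-dimethyl-2-(triethylsilyloxy)pent-4-enamide | C=CC[C@@](C)(O[Si](CC)(CC)CC)C(=O)N(C)OC | intermediate
9 | bromomagnesium hemiaminal adduct of 8 with MeMgBr | C=CC[C@@](C)(O[Si](CC)(CC)CC)C(C)(O[Mg]Br)N(C)OC | intermediate
10 | (3R)-3-methyl-3-(triethylsilyloxy)hex-5-en-2-one | C=CC[C@@](C)(O[Si](CC)(CC)CC)C(C)=O | intermediate
11 | ozonide (1,2,4-trioxolane) of 10 | C1OC(C[C@@](C)(O[Si](CC)(CC)CC)C(C)=O)OO1 | intermediate
12 | (3R)-3-methyl-4-oxo-3-(triethylsilyloxy)pentanal | O=CC[C@@](C)(O[Si](CC)(CC)CC)C(C)=O | intermediate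
13 | methyl (Z)-3-iodoprop-2-enoate | COC(=O)/C=C\I | starting material
14 | methyl (2Z,4S,6R)-4-hydroxy-6-methyl-7-oxo-6-(triethylsilyloxy)oct-2-enoate | COC(=O)/C=C\[C@@H](O)C[C@@](C)(O[Si](CC)(CC)CC)C(C)=O | intermediate
15 | (5S)-5-[(2R)-2-methyl-3-oxo-2-(triethylsilyloxy)butyl]furan-2(5H)-one | O=C1O[C@H](C=C1)C[C@@](C)(O[Si](CC)(CC)CC)C(C)=O | intermediate
16 | trimethylsilyl ketene acetal of the 4-vinyl lactone | C[Si](C)(C)OC1=C[C@@H](C=C)[C@H](C[C@@](C)(O[Si](CC)(CC)CC)C(C)=O)O1 | intermediate
17 | (3S,4R,5S)-3-[(dimethylamino)methyl]-4-ethenyl-5-[(2R)-2-methyl-3-oxo-2-(triethylsilyloxy)butyl]oxolan-2-one | O=C1O[C@@H](C[C@@](C)(O[Si](CC)(CC)CC)C(C)=O)[C@H](C=C)[C@H]1CN(C)C | intermediate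
18 | (3S,4R,5S)-3-[(dimethylamino)methyl]-5-[(2R)-2-methyl-3-oxo-2-(triethylsilyloxy)butyl]-2-oxooxolane-4-carbaldehyde | O=C1O[C@@H](C[C@@](C)(O[Si](CC)(CC)CC)C(C)=O)[C@H](C=O)[C@H]1CN(C)C | intermediate
19 | (3S,4R,5S)-4-(dimethoxymethyl)-3-[(dimethylamino)methyl]-5-[(2R)-2-methyl-3-oxo-2-(triethylsilyloxy)butyl]oxolan-2-one | O=C1O[C@@H](C[C@@](C)(O[Si](CC)(CC)CC)C(C)=O)[C@H](C(OC)OC)[C@H]1CN(C)C | intermediate
20 | propargyl alcohol | C#CCO | starting material
21 | (Z)-alkenylmagnesium alkoxide from carbomagnesiation of 20 | Br[Mg]OC/C(C)=C\[Mg]Br | intermediate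
22 | (Z)-3-iodo-2-methylprop-2-en-1-ol | OC/C(C)=C\I | intermediate
23 | (Z)-3-iodo-2-methylprop-2-enal | O=C/C(C)=C\I | intermediate
24 | lithium enolate of 19 at the methyl ketone | O=C1O[C@@H](C[C@@](C)(O[Si](CC)(CC)CC)C(=C)O[Li])[C@H](C(OC)OC)[C@H]1CN(C)C | intermediate
25 | aldol adduct (C3 hydroxy, C1 ketone; C3 epimers) | O=C1O[C@@H](C[C@@](C)(O[Si](CC)(CC)CC)C(=O)CC(O)/C(C)=C\I)[C@H](C(OC)OC)[C@H]1CN(C)C | intermediate
26 | 1,3-diketone (C1 and C3 carbonyls) | O=C1O[C@@H](C[C@@](C)(O[Si](CC)(CC)CC)C(=O)CC(=O)/C(C)=C\I)[C@H](C(OC)OC)[C@H]1CN(C)C | intermediate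
27 | desilylated hydroxy diketone with free C6 aldehyde | O=C1O[C@@H](C[C@@](C)(O)C(=O)CC(=O)/C(C)=C\I)[C@H](C=O)[C@H]1CN(C)C | intermediate
28 | furanone aldehyde (ring A and ring B, Z-alkenyl iodide, C6 aldehyde) | O=C1O[C@@H](C[C@@]2(C)OC(=CC2=O)/C(C)=C\I)[C@H](C=O)[C@H]1CN(C)C | intermediate
29 | Z-alkenylchromium dichloride from 28 | O=C1O[C@@H](C[C@@]2(C)OC(=CC2=O)/C(C)=C\[Cr](Cl)Cl)[C@H](C=O)[C@H]1CN(C)C | intermediate
30 | chromium alkoxide of the macrocyclic alcohol | CN(C)C[C@H]1C(=O)O[C@H]2C[C@@]3(C)OC(=CC3=O)/C(C)=C\[C@@H](O[Cr](Cl)Cl)[C@H]12 | intermediate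
31 | macrocyclic alcohol (6R; trans lactone; C10 R; C11 S) | CN(C)C[C@H]1C(=O)O[C@H]2C[C@@]3(C)OC(=CC3=O)/C(C)=C\[C@@H](O)[C@H]12 | intermediate
32 | (E)-2-methylbut-2-en-1-ol | C/C=C(\C)CO | starting material
33 | (2R,3R)-2,3-epoxy-2-methylbutan-1-ol | OC[C@@]1(C)O[C@@H]1C | intermediate
34 | (2S,3R)-2,3-dimethyloxirane-2-carboxylic acid | OC(=O)[C@@]1(C)O[C@@H]1C | intermediate
35 | mixed anhydride of 34 with 2,4,6-trichlorobenzoic acid | O=C(OC(=O)[C@@]1(C)O[C@@H]1C)c1c(Cl)cc(Cl)cc1Cl | intermediate
36 | C6 (2S,3R)-2,3-dimethyloxirane-2-carboxylate of 31 | CN(C)C[C@H]1C(=O)O[C@H]2C[C@@]3(C)OC(=CC3=O)/C(C)=C\[C@@H](OC(=O)[C@@]3(C)O[C@@H]3C)[C@H]12 | intermediate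
37 | trimethylammonium iodide (methiodide) of 36 | C[N+](C)(C)C[C@H]1C(=O)O[C@H]2C[C@@]3(C)OC(=CC3=O)/C(C)=C\[C@@H](OC(=O)[C@@]3(C)O[C@@H]3C)[C@H]12.[I-] | intermediate
38 | CNP0258430.2: (6R,7R,8S,10R)-1-oxo-3,10-epoxygermacra-2,4Z,11(13)-trien-12,8-olide 6-[(2S,3R)-2,3-dimethyloxirane-2-carboxylate] | C=C1C(=O)O[C@H]2C[C@@]3(C)OC(=CC3=O)/C(C)=C\[C@@H](OC(=O)[C@@]3(C)O[C@@H]3C)[C@H]12 | target

**Count and risks**

Total: 19 steps. Longest linear sequence: 15 steps (steps 1–9, 12–15, 18 and 19).

Steps most likely to fail:

1. Step 15. Facial selectivity at the aldehyde during ring closure may be poor or reversed, since the allylic-strain/ring-constraint model is untested on this skeleton; intermolecular coupling or protodeiodination may also compete if closure is slow. Fallback: setting out from 28, the closure is run as before and the undesired (6S)-alcohol F1, alone or mixed with 31, is oxidised with Dess–Martin periodinane to the C6 ketone F2. Reagent-controlled 1,2-reduction of F2 with a CBS oxazaborolidine and catecholborane (antipode chosen to give 6R) comes back to the route at 31. C6 is then set by reduction of the closed ring and not in the closure.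

2. Step 7. The Z geometry may be lost at the alkenylchromium stage, so that the hydroxy enoate cannot lactonise; beta-elimination of silanol from aldehyde 12 may also erode material. Fallback: setting out from 12, ligand-controlled Nozaki–Hiyama–Kishi addition of vinyl bromide (CrCl2, the appropriate enantiomer of the same sulfonamide ligand, Et3N, NiCl2 cat.) gives (3R,5S)-5-hydroxy-3-methyl-3-(triethylsilyloxy)hept-6-en-2-one F3. Acylation with acryloyl chloride and Et3N gives the acrylate F4, and ring-closing metathesis with second-generation Grubbs catalyst comes back to the route at 15. No alkene geometry has to survive the organochromium stage.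

3. Step 12. Deprotonation may compete at the lactone, and the labile Z-iodoenal 23 may isomerise or decompose under strongly basic conditions. Fallback: setting out from 22 and 19, alcohol 22 is oxidised (TEMPO, PhI(OAc)2, aqueous MeCN) to (Z)-3-iodo-2-methylprop-2-enoic acid F5, which is activated as 1-[(Z)-3-iodo-2-methylprop-2-enoyl]-1H-benzotriazole F6 (benzotriazole, dicyclohexylcarbodiimide). C-acylation of ketone 19 with F6 under soft enolisation (MgBr2·OEt2, iPr2NEt, CH2Cl2), which enolises ketones but not lactones, gives the diketone directly and comes back to the route at 26; steps 11 to 13 are then not needed.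

**Further compounds**

F1 | step 15 | (6S)-epimer of macrocyclic alcohol 31 | CN(C)C[C@H]1C(=O)O[C@H]2C[C@@]3(C)OC(=CC3=O)/C(C)=C\[C@H](O)[C@H]12
F2 | step 15 | C6 ketone (6-oxo analogue of 31) | CN(C)C[C@H]1C(=O)O[C@H]2C[C@@]3(C)OC(=CC3=O)/C(C)=C\C(=O)[C@H]12
F3 | step 7 | (3R,5S)-5-hydroxy-3-methyl-3-(triethylsilyloxy)hept-6-en-2-one | C=C[C@@H](O)C[C@@](C)(O[Si](CC)(CC)CC)C(C)=O
F4 | step 7 | acrylate ester of F3 | C=CC(=O)O[C@H](C=C)C[C@@](C)(O[Si](CC)(CC)CC)C(C)=O
F5 | step 12 | (Z)-3-iodo-2-methylprop-2-enoic acid | OC(=O)/C(C)=C\I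
F6 | step 12 | 1-[(Z)-3-iodo-2-methylprop-2-enoyl]-1H-benzotriazole | O=C(/C(C)=C\I)n1nnc2ccccc12
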